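If E and Z fall together at a rate that follows the G charged, one number carries the earlier runs over to a new flask.

the same everywhere: Q 10 mM

| flask | G | remark | time |
|---|---|---|---|
| south-east | 0.17 mM | run made earlier |  |
| south | 0.26 mM | run made earlier |  |
| flask | 0.12 mM |  | 50 min |

| run | time / min | E / % | Z / % |
|---|---|---|---|
| south-east | 2.50 | 30.3 | 46.0 |
| south-east | 4.00 | 28.2 | 43.5 |
| south-east | 6.00 | 27.3 | 40.5 |
| south-east | 10.0 | 23.3 | 35.4 |
| south-east | 20.0 | 16.7 | 26.3 |
| south-east | 30.0 | 12.3 | 17.7 |
| south | 2.50 | 29.1 | 44.4 |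
| south | 4.00 | 27.0 | 40.8 |
| south | 6.00 | 23.8 | 37.3 |
| south | 10.0 | 19.8 | 30.3 |
| south | 20.0 | 12.2 | 18.9 |
| south | 30.0 | 7.3 | 11.2 |

(scatter of a reading: 0.3 percentage points)

1. ratio of E to Z at 1.0 s
2. ratio of E to Z at 50 s
3. ratio of E to Z at 50 min



From the first to the last reading, E+Z falls first-order at 0.0339 min⁻¹ in the south-east run and 0.0502 min⁻¹ in the south run. These rates stand in the ratio 1.48, and the G charges in the ratio 1.53. Each rate over its G gives 0.200 min⁻¹ mM⁻¹ and 0.193 min⁻¹ mM⁻¹, so the drain per G is 0.196 min⁻¹ mM⁻¹: the pseudo-first-order rate of fall of E+Z divided by the G charged.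

The flask's curve of E+Z starts at nothing, since the charge holds neither E nor Z. In both earlier runs E+Z falls from the first reading at 2.50 min onward, so in those runs the knee of the curve lies before that reading. The south-east tail, drawn back to zero time, meets 83.1% of the Q charged. From there the flask should fall at 0.0236 min⁻¹, a half-life of 29.4 min, and reach 25.6% at 50 min. The ratio of E to Z reads 0.659 at the first south-east reading and 0.652 at the last south reading, so I expect that level at 50 min. Before the first reading no ratio has been read.

The forecast gives 0.655, 0.655 and 0.655, and says of the earliest time: “my best guess is the same value, but very uncertain”.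

The flask gives 2.64, 1.04 and 0.661.

    G + E → G + D (k = 9.80 M⁻¹ s⁻¹)
    Q + G ⇌ Z + G, rate k2*[Q]*[G] forward; the back reaction follows from the equilibrium constant (K = 2.90, k = 340 M⁻¹ s⁻¹)
    Q ⇌ E (K = 2.00, k = 0.110 s⁻¹)

At 50.0 min the flask holds 25.6% as E+Z, beside the 25.6% reckoned. For the neighbour with 0.072 mM of G, the drain per G gives 41.0%, and that flask holds 40.7%. In the flask, Q has a half-life of 0.11 min by its forward turning into E alone, shorter than the 0.28 min by its forward turning into Z alone at 0.113 min. The constants with the G charged to the flask put the forward rate of Q into E over that of Q into Z at 2.70, beside the 2.64 of E to Z at 1.0 s.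

(The numbers in the tables were computed for substances that don't exist; noise was put on by code.)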